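**Retrosynthetic overview**

1. The C10–C11 oxirane (ring C) goes in last by reagent-controlled Shi epoxidation of a prenyl alkene; before that, all three angelates are installed in one flask on an epoxy-triol.
2. The ring oxygens of the epoxy-triol come, without protecting groups, from axial hydride delivery at C2, enolate hydroxylation at C1 and a Weitz–Scheffer 3,4-oxirane (ring B) on a carvone-type enone.
3. Key disconnection: C8–C9 together with the 8S centre, in one catalytic linear prenylboration of an unprotected keto-enal with a tertiary allylboronate. This replaces the customary C7–C8 vinyl-metal/aldehyde union of two protected halves.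
4. The keto-enal arises by allylic C–H oxidation of the isopropenyl CH3 of (S)-carvone, which supplies ring A (the cyclohexane), C7, C8, C14, C15 and the C6 stereocentre.
5. Ring order: ring A is bought with carvone, ring B is formed in step 3, ring C in step 7.

Locants used in names (bisabolane numbering): ring C1–C6 (oxygen on C1 and C2, methyl C15 on C3, side chain on C6); chain C7(=C14)–C8–C9–C10–C11(C12)(C13).

Assumption: the target is taken exactly as the given SMILES (all three esters are angelates, i.e. (Z)-2-methylbut-2-enoates), and the pinacol (2-methylbut-3-en-2-yl)boronate used in step 2 is treated as a catalogue reagent.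

**Route**

Step 1
Reactants: 1 (S)-carvone
Product: 3 (S)-2-(4-methyl-5-oxocyclohex-3-en-1-yl)prop-2-enal, via 10-hydroxycarvone 2 (not isolated)
Conditions: SeO2 (0.3 equiv), t-BuOOH (3 equiv), CH2Cl2, 25 °C; then MnO2 (excess), CH2Cl2, 25 °C
Reagents that add atoms: selenium dioxide, O=[Se]=O; tert-butyl hydroperoxide, CC(C)(C)OO
Why: Sharpless–Umbreit allylic oxidation (selenium ene reaction then [2,3]-sigmatropic shift) takes the CH3 of the electron-rich 1,1-disubstituted isopropenyl group rather than the electron-poor enone, and MnO2 then oxidises only the primary allylic alcohol, so C8 reaches the aldehyde level without touching the C6 stereocentre.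

Step 2
Reactants: 3 (S)-2-(4-methyl-5-oxocyclohex-3-en-1-yl)prop-2-enal; 4 2-(2-methylbut-3-en-2-yl)-4,4,5,5-tetramethyl-1,3,2-dioxaborolane
Product: 6 (6S,8S)-8-hydroxybisabola-3,7(14),10-trien-2-one, via pinacol borate ester 5 (not isolated)
Conditions: (S)-TRIP [(S)-3,3′-bis(2,4,6-triisopropylphenyl)-1,1′-binaphthyl-2,2′-diyl hydrogen phosphate] (5 mol %), 4 Å MS, PhMe, −30 → 0 °C; then aq NaHCO3
Reagents that add atoms: 4, 2-(2-methylbut-3-en-2-yl)-4,4,5,5-tetramethyl-1,3,2-dioxaborolane, C=CC(C)(C)B1OC(C)(C)C(C)(C)O1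
Why: Proposed new method: in this chiral-phosphoric-acid-catalysed allylboration boron sits on the tertiary carbon of 4, so the closed six-membered chair transition state can only join the aldehyde carbon to the unsubstituted CH2 terminus (linear prenyl, no reverse-prenyl isomer), while the (S)-acid, hydrogen-bonded to a boronate oxygen and the formyl C–H, should direct attack to the Si face of the aldehyde (far more reactive than the enone ketone) and so set 8S; the closest known reactions are the TRIP-catalysed allylboration of aldehydes with allyl-Bpin, where the (R)-acid attacks the Re face, and the uncatalysed linear prenylation of aldehydes by pinacol (1,1-dimethylallyl)boronate.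

Step 3
Reactants: 6 (6S,8S)-8-hydroxybisabola-3,7(14),10-trien-2-one
Product: 7 (3S,4S,6S,8S)-3,4-epoxy-8-hydroxybisabola-7(14),10-dien-2-one
Conditions: 30% aq H2O2, NaOH (0.2 equiv), MeOH, 0 °C
Reagents that add atoms: hydrogen peroxide, OO
Why: Weitz–Scheffer nucleophilic epoxidation, in which hydroperoxide adds to C4 of the enone axially and anti to the C6 side chain (as with carvone itself) and the enolate closes the oxirane on that face, gives the 3,4-epoxide trans to C6 while the three isolated alkenes are inert to the hydroperoxide anion.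

Step 4
Reactants: 7 (3S,4S,6S,8S)-3,4-epoxy-8-hydroxybisabola-7(14),10-dien-2-one
Product: 9 (1R,3S,4S,6R,8S)-3,4-epoxy-1,8-dihydroxybisabola-7(14),10-dien-2-one, via disodium enolate alkoxide 8 (not isolated)
Conditions: NaN(SiMe3)2 (2.3 equiv), THF, −78 °C; then 2-(phenylsulfonyl)-3-phenyloxaziridine (1.3 equiv), −78 °C; then AcOH
Reagents that add atoms: 2-(phenylsulfonyl)-3-phenyloxaziridine, O=S(=O)(c1ccccc1)N1OC1c1ccccc1
Why: In this Davis enolate α-hydroxylation C3 is quaternary, so only C1 can be deprotonated (the 8-OH rides along as its alkoxide), and the oxaziridine transfers oxygen to the enolate face anti to the adjacent C6 side chain, giving the 1,6-trans alcohol (1R).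

Step 5
Reactants: 9 (1R,3S,4S,6R,8S)-3,4-epoxy-1,8-dihydroxybisabola-7(14),10-dien-2-one
Product: 10 (1R,2S,3R,4S,6R,8S)-3,4-epoxybisabola-7(14),10-diene-1,2,8-triol
Conditions: NaBH4, CeCl3·7H2O, MeOH, −78 → −40 °C
Reagents that add atoms: none
Why: In this Luche-type ketone reduction, with 1-OH and the C6 chain equatorial, the small hydride adds axially to C2 from the face opposite the C3 methyl group (the face carrying the oxirane oxygen and 1-OH), so the new 2-OH is equatorial, trans to 1-OH and anti to the oxirane (the descriptor at C3 changes from S to R only because the ketone is gone).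

Step 6
Reactants: 10 (1R,2S,3R,4S,6R,8S)-3,4-epoxybisabola-7(14),10-diene-1,2,8-triol; 11 angelic acid
Product: 13 (1R,2S,3S,4S,6R,8S)-3,4-epoxybisabola-7(14),10-diene-1,2,8-triyl tris[(Z)-2-methylbut-2-enoate], via angelic 2,4,6-trichlorobenzoic anhydride 12 (not isolated)
Conditions: 11 (9 equiv), 2,4,6-trichlorobenzoyl chloride (9 equiv), Et3N (18 equiv), PhMe, 25 °C, 2 h; then 10, 80 °C
Reagents that add atoms: 11, angelic acid [(Z)-2-methylbut-2-enoic acid], C/C=C(/C)C(=O)O
Why: Yamaguchi-type mixed-anhydride esterification run without a nucleophilic pyridine catalyst (Greene's angelate protocol) acylates the three secondary alcohols at oxygen only, so every carbinol centre is retained and the (Z)-alkene of the angeloyl group is not isomerised to tiglate.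

Step 7
Reactants: 13 (1R,2S,3S,4S,6R,8S)-3,4-epoxybisabola-7(14),10-diene-1,2,8-triyl tris[(Z)-2-methylbut-2-enoate]
Product: 14 (1R,2S,3S,4S,6R,8S,10R)-3,4:10,11-diepoxybisabol-7(14)-ene-1,2,8-triyl tris[(Z)-2-methylbut-2-enoate]
Conditions: D-fructose-derived Shi ketone (1,2:4,5-di-O-isopropylidene-β-D-erythro-2,3-hexodiulo-2,6-pyranose, 0.3 equiv), KHSO5 (as 2KHSO5·KHSO4·K2SO4), K2CO3, Bu4NHSO4, MeCN–CH2(OMe)2/aq Na2B4O7 buffer (pH 10.5), 0 °C
Reagents that add atoms: potassium peroxymonosulfate (KHSO5), [K+].[O-]S(=O)(=O)OO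
Why: In this Shi asymmetric epoxidation the chiral dioxirane reacts through a spiro transition state with the only electron-rich trisubstituted alkene (C10=C11), the D-fructose-derived ketone delivering oxygen to the face that gives R at the CH carbon of R–CH=CMe2 alkenes, while the hindered C7=C14 alkene flanked by acyloxy carbons and the conjugated angelate alkenes are too electron-poor to compete.

**Compound list**

1 | (S)-carvone | C=C(C)[C@H]1CC=C(C)C(=O)C1 | starting material
2 | (S)-5-(3-hydroxyprop-1-en-2-yl)-2-methylcyclohex-2-en-1-one (10-hydroxycarvone) | C=C(CO)[C@H]1CC=C(C)C(=O)C1 | intermediate (not isolated)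
3 | (S)-2-(4-methyl-5-oxocyclohex-3-en-1-yl)prop-2-enal | C=C(C=O)[C@H]1CC=C(C)C(=O)C1 | intermediate
4 | 2-(2-methylbut-3-en-2-yl)-4,4,5,5-tetramethyl-1,3,2-dioxaborolane | C=CC(C)(C)B1OC(C)(C)C(C)(C)O1 | starting material
5 | (6S,8S)-8-[(4,4,5,5-tetramethyl-1,3,2-dioxaborolan-2-yl)oxy]bisabola-3,7(14),10-trien-2-one | C=C([C@H](CC=C(C)C)OB1OC(C)(C)C(C)(C)O1)[C@H]1CC=C(C)C(=O)C1 | intermediate (not isolated)
6 | (6S,8S)-8-hydroxybisabola-3,7(14),10-trien-2-one | C=C([C@H](CC=C(C)C)O)[C@H]1CC=C(C)C(=O)C1 | intermediate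
7 | (3S,4S,6S,8S)-3,4-epoxy-8-hydroxybisabola-7(14),10-dien-2-one | C=C([C@H](CC=C(C)C)O)[C@H]1C[C@@H]2O[C@]2(C)C(=O)C1 | intermediate
8 | disodium (3S,4S,6S,8S)-3,4-epoxybisabola-1,7(14),10-triene-2,8-diolate | C=C([C@H](CC=C(C)C)[O-])[C@H]1C[C@@H]2O[C@]2(C)C([O-])=C1.[Na+].[Na+] | intermediate (not isolated)
9 | (1R,3S,4S,6R,8S)-3,4-epoxy-1,8-dihydroxybisabola-7(14),10-dien-2-one | C=C([C@H](CC=C(C)C)O)[C@H]1C[C@@H]2O[C@]2(C)C(=O)[C@@H]1O | intermediate
10 | (1R,2S,3R,4S,6R,8S)-3,4-epoxybisabola-7(14),10-diene-1,2,8-triol | C=C([C@H](CC=C(C)C)O)[C@H]1C[C@@H]2O[C@]2(C)[C@@H](O)[C@@H]1O | intermediate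
11 | angelic acid, (Z)-2-methylbut-2-enoic acid | C/C=C(/C)C(=O)O | starting material
12 | (Z)-2-methylbut-2-enoic 2,4,6-trichlorobenzoic anhydride | C/C=C(/C)C(=O)OC(=O)c1c(Cl)cc(Cl)cc1Cl | intermediate (not isolated)
13 | (1R,2S,3S,4S,6R,8S)-3,4-epoxybisabola-7(14),10-diene-1,2,8-triyl tris[(Z)-2-methylbut-2-enoate] | C=C([C@H](CC=C(C)C)OC(=O)/C(C)=C\C)[C@H]1C[C@@H]2O[C@]2(C)[C@@H](OC(=O)/C(C)=C\C)[C@@H]1OC(=O)/C(C)=C\C | intermediate
14 | (1R,2S,3S,4S,6R,8S,10R)-3,4:10,11-diepoxybisabol-7(14)-ene-1,2,8-triyl tris[(Z)-2-methylbut-2-enoate] (CNP0258231.1) | C=C([C@H](C[C@H]1OC1(C)C)OC(=O)/C(C)=C\C)[C@H]1C[C@@H]2O[C@]2(C)[C@@H](OC(=O)/C(C)=C\C)[C@@H]1OC(=O)/C(C)=C\C | target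

**Step count and risk**

Total step count: 7. Longest linear sequence: 7 steps (1 → 14).

The three steps most likely to fail are steps 1, 2 and 6.

Step 1 is at risk because selenium-based C–H oxidation of the isopropenyl group is often low-yielding and can give over-oxidised or ring-oxidised material. The fallback sets out from 1: ene-type allylic chlorination with Ca(OCl)2/CO2 (CH2Cl2–H2O, 0 °C) gives (S)-10-chlorocarvone F1. Ganem oxidation of the allylic chloride with Me3NO (DMSO, 25 °C) then delivers the aldehyde and rejoins the route at 3.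

Step 2 is at risk because the catalytic linear prenylboration is unproven for this boronate; rate or facial control may be inadequate on the keto-enal. The fallback sets out from 3: Brown allylboration with (Ipc)2B(allyl) made from (+)-α-pinene (Et2O, −78 °C, non-oxidative ethanolamine work-up), the reagent that adds to the Si face, gives (S)-5-[(S)-3-hydroxyhexa-1,5-dien-2-yl]-2-methylcyclohex-2-en-1-one F2. Cross-metathesis of its vinyl group with 2-methyl-2-butene (second-generation Grubbs catalyst, RuCl2(=CHPh)(PCy3)(H2IMes), CH2Cl2, 40 °C) rejoins the route at 6.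

Step 6 is at risk because three hindered secondary alcohols must be acylated at 80 °C without Z-to-E isomerisation of the angeloyl groups. The fallback sets out from 10: Steglich esterification with 2-[bis(2,2,2-trifluoroethoxy)phosphoryl]propanoic acid (EDC·HCl, DMAP, CH2Cl2, 25 °C) gives (1R,2S,3S,4S,6R,8S)-3,4-epoxybisabola-7(14),10-diene-1,2,8-triyl tris{2-[bis(2,2,2-trifluoroethoxy)phosphoryl]propanoate} F3. A threefold Still–Gennari olefination (KN(SiMe3)2, 18-crown-6, THF, −78 °C, then acetaldehyde) builds the three (Z)-2-methylbut-2-enoates on the substrate and rejoins the route at 13.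

Further compounds
F1 | step 1 | (S)-5-(3-chloroprop-1-en-2-yl)-2-methylcyclohex-2-en-1-one [(S)-10-chlorocarvone] | C=C(CCl)[C@H]1CC=C(C)C(=O)C1
F2 | step 2 | (S)-5-[(S)-3-hydroxyhexa-1,5-dien-2-yl]-2-methylcyclohex-2-en-1-one | C=C([C@H](CC=C)O)[C@H]1CC=C(C)C(=O)C1
F3 | step 6 | (1R,2S,3S,4S,6R,8S)-3,4-epoxybisabola-7(14),10-diene-1,2,8-triyl tris{2-[bis(2,2,2-trifluoroethoxy)phosphoryl]propanoate}, epimer mixture at the three phosphonate-bearing carbons | C=C([C@H](CC=C(C)C)OC(=O)C(C)P(=O)(OCC(F)(F)F)OCC(F)(F)F)[C@H]1C[C@@H]2O[C@]2(C)[C@@H](OC(=O)C(C)P(=O)(OCC(F)(F)F)OCC(F)(F)F)[C@@H]1OC(=O)C(C)P(=O)(OCC(F)(F)F)OCC(F)(F)F
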